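A ratio opens the reckoning: step 4 comes to rest with isomer of the product over target at 0.35, and I reckoned the amounts asked for from that ratio and from the competition for substrate.

    substrate ⇌ intermediate (K1 = 0.014, k1 = 0.030 s⁻¹)
    intermediate → target (k2 = 1.4 s⁻¹)
    2 substrate → homo dimer (k3 = 0.13 L mol⁻¹ s⁻¹)
    target ⇌ isomer of the product (K4 = 0.35, k4 = 0.0058 s⁻¹)

- theta: substrate 0.055 M; time 2.5 min
- epsilon: substrate 0.055 M; time 8.0 min

1. which of these there is most of at the end, counted by the substrate in it, theta (isomer of the product / target / substrate / intermediate)
2. which of these there is most of at the end, counted by the substrate in it, epsilon (isomer of the product / target / substrate / intermediate)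
3. amount of the one of these that there is most of at the end, in percent of the substrate charged, theta
4. amount of the one of these that there is most of at the end, in percent of the substrate charged, epsilon

- a species is counted by the substrate in it: one homo dimer counts as two
- a step written with two of one species runs at k times the square of its concentration and takes two of it each time
- run time (theta): 2.5 min

1. I took the intermediate as quasi-steady, since it left at 3.54 s⁻¹, far faster than it was formed per unit of substrate, and so substrate passed to target at 0.0119 s⁻¹.

2. Dimerisation began at 0.0143 s⁻¹, which gave me a ratio of 1.21 between the two routes at the start. Integrating that competition, I found 65.6% of the charge finally reaching the target and isomer pair.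

3. I then defined the rest share, target over target plus isomer of the product at equilibrium of step 4 (thermodynamic control within the pair), as 0.741, which stood 24 percentage points above the even split I used as the zero of my scale. This gave 48.6% target for epsilon.

4. For theta, the same integral gave 0.169 as the decay factor, 8.44% substrate left and 57.6% in the pair, hence 42.6% target.

5. That last link was weak: my reckoning still left 8.44% substrate in theta at the end, and that substrate was still feeding the pair. I reforged it with the relaxation rate 0.0224 s⁻¹, faster than the feed's decay 0.0131 s⁻¹, which put target 2.79% ahead of its rest share, and I committed to 45.4% for theta.

The forecast named target for theta and target for epsilon, at 45% and 48.5%, the first a little below mine; in its words, “The target/isomer pair relaxes in about 45 s toward a 74:26 split, so the target leads in both runs”.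

The simulation gave target at 44.9% in theta and target at 48.6% in epsilon. In theta, the pair's relaxation half-life of 0.516 min was shorter than the run of 2.5 min. Target's share of the pair in theta was 0.781, above the rest share of 0.741. In epsilon, target held 48.6% and isomer of the product 16.9%, a share of 0.741, level with the rest share.

(The constants belong to no real substance, and the outcome is calculated.)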